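**Retrosynthetic overview**
1. No ring is formed. All three benzene rings are bought: rings A and B come from 2,4-dihydroxy-6-methylbenzaldehyde and ring C from methyl orsellinate. The only skeletal bonds made are the two depside C(=O)–OAr bonds.
2. The last disconnection is the two benzyl ethers on ring A, removed by one global hydrogenolysis.
3. The B–C ester comes from the A–B carboxylic acid and the non-chelated 4-OH of methyl orsellinate.
4. The A–B acid comes from the A–B aldehyde. CHO serves as latent CO2H, so ring B needs no protecting group, and the 2'-OMe goes on once the A–B ester has blocked the 4'-OH.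
5. The A–B ester comes from 2,4-bis(benzyloxy)-6-methylbenzoic acid (same aldehyde, dibenzylated then oxidised) and the non-chelated 4-OH of the aldehyde. Assembly order is A, then A–B, then A–B–C.

Assumption: the SMILES has no stereocentre, stereogenic axis or double-bond geometry, so the target is achiral and no stereocontrol is needed; 1 and 8 are taken as commercially available.

**Step 1**
Reactants: 1 2,4-dihydroxy-6-methylbenzaldehyde
Product: 2 2,4-bis(benzyloxy)-6-methylbenzaldehyde
Conditions: BnBr (2.5 equiv), K2CO3 (3 equiv), DMF, 60 °C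
Reagents that add atoms: benzyl bromide, BrCc1ccccc1
Why: Williamson ether synthesis in which excess benzyl bromide and carbonate in warm DMF alkylate both phenoxides, including the chelated 2-OH, while the aldehyde is inert and no stereocentre is created.

**Step 2**
Reactants: 2 2,4-bis(benzyloxy)-6-methylbenzaldehyde
Product: 3 2,4-bis(benzyloxy)-6-methylbenzoic acid
Conditions: NaClO2 (3 equiv), NaH2PO4 (3 equiv), 2-methyl-2-butene (15 equiv), t-BuOH/THF/H2O, 0 °C → rt
Reagents that add atoms: sodium chlorite, [Na+].[O-]Cl=O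
Why: Pinnick oxidation, in which buffered chlorous acid adds to the aldehyde and fragments to the acid even with two ortho substituents, while the alkene traps HOCl before it can chlorinate the electron-rich ring.

**Step 3**
Reactants: 3 2,4-bis(benzyloxy)-6-methylbenzoic acid; 1 2,4-dihydroxy-6-methylbenzaldehyde
Product: 5 4-formyl-3-hydroxy-5-methylphenyl 2,4-bis(benzyloxy)-6-methylbenzoate, via mixed trifluoroacetic anhydride 4 (not isolated)
Conditions: TFAA (4 equiv), toluene, 0 °C → rt; aq NaHCO3 work-up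
Reagents that add atoms: none
Why: Mixed-anhydride esterification (trifluoroacetic anhydride method), in which the hindered electron-rich acid forms the strongly electrophilic acyl trifluoroacetate 4, which acylates only the free 4-OH of 1 because the 2-OH is hydrogen-bonded to and shielded by the formyl group.

**Step 4**
Reactants: 5 4-formyl-3-hydroxy-5-methylphenyl 2,4-bis(benzyloxy)-6-methylbenzoate
Product: 6 4-formyl-3-methoxy-5-methylphenyl 2,4-bis(benzyloxy)-6-methylbenzoate
Conditions: MeI (3 equiv), K2CO3 (2 equiv), DMF, rt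
Reagents that add atoms: iodomethane, CI
Why: Williamson O-methylation of the only remaining phenol under mild carbonate conditions, which the di-ortho-substituted aryl ester is too hindered to be cleaved by.

**Step 5**
Reactants: 6 4-formyl-3-methoxy-5-methylphenyl 2,4-bis(benzyloxy)-6-methylbenzoate
Product: 7 4-{[2,4-bis(benzyloxy)-6-methylbenzoyl]oxy}-2-methoxy-6-methylbenzoic acid
Conditions: NaClO2 (3 equiv), NaH2PO4 (3 equiv), 2-methyl-2-butene (20 equiv), t-BuOH/THF/H2O, 0 °C → rt
Reagents that add atoms: sodium chlorite, [Na+].[O-]Cl=O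
Why: Pinnick oxidation at about pH 4 converts the latent carboxyl group into the acid without touching the depside ester, the benzyl ethers or the methyl ether.

**Step 6**
Reactants: 7 4-{[2,4-bis(benzyloxy)-6-methylbenzoyl]oxy}-2-methoxy-6-methylbenzoic acid; 8 methyl 2,4-dihydroxy-6-methylbenzoate (methyl orsellinate)
Product: 10 methyl 4-[(4-{[2,4-bis(benzyloxy)-6-methylbenzoyl]oxy}-2-methoxy-6-methylbenzoyl)oxy]-2-hydroxy-6-methylbenzoate, via mixed trifluoroacetic anhydride 9 (not isolated)
Conditions: TFAA (4 equiv), toluene, 0 °C → rt; aq NaHCO3 work-up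
Reagents that add atoms: none
Why: The same mixed-anhydride esterification, in which acyl trifluoroacetate 9 is attacked by the free 4-OH of 8 while the 2-OH stays chelated to the ester carbonyl and unreactive.

**Step 7**
Reactants: 10 methyl 4-[(4-{[2,4-bis(benzyloxy)-6-methylbenzoyl]oxy}-2-methoxy-6-methylbenzoyl)oxy]-2-hydroxy-6-methylbenzoate
Product: 11 methyl 4-[(4-{[2,4-dihydroxy-6-methylbenzoyl]oxy}-2-methoxy-6-methylbenzoyl)oxy]-2-hydroxy-6-methylbenzoate (CNP0563156.0)
Conditions: H2 (1 atm), 10% Pd/C, EtOAc, rt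
Reagents that add atoms: none
Why: Catalytic hydrogenolysis cleaves only the two benzylic C–O bonds, and in a neutral non-nucleophilic solvent the two depside esters, the methyl ester and the methyl ether are untouched, giving the achiral target.

**Compound list**
1 | 2,4-dihydroxy-6-methylbenzaldehyde (orsellinaldehyde) | Cc1cc(O)cc(O)c1C=O | starting material
2 | 2,4-bis(benzyloxy)-6-methylbenzaldehyde | Cc1cc(OCc2ccccc2)cc(OCc2ccccc2)c1C=O | intermediate
3 | 2,4-bis(benzyloxy)-6-methylbenzoic acid | Cc1cc(OCc2ccccc2)cc(OCc2ccccc2)c1C(=O)O | intermediate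
4 | 2,4-bis(benzyloxy)-6-methylbenzoic trifluoroacetic anhydride | Cc1cc(OCc2ccccc2)cc(OCc2ccccc2)c1C(=O)OC(=O)C(F)(F)F | intermediate
5 | 4-formyl-3-hydroxy-5-methylphenyl 2,4-bis(benzyloxy)-6-methylbenzoate | Cc1cc(OCc2ccccc2)cc(OCc2ccccc2)c1C(=O)Oc1cc(C)c(C=O)c(O)c1 | intermediate
6 | 4-formyl-3-methoxy-5-methylphenyl 2,4-bis(benzyloxy)-6-methylbenzoate | Cc1cc(OCc2ccccc2)cc(OCc2ccccc2)c1C(=O)Oc1cc(C)c(C=O)c(OC)c1 | intermediate
7 | 4-{[2,4-bis(benzyloxy)-6-methylbenzoyl]oxy}-2-methoxy-6-methylbenzoic acid | Cc1cc(OCc2ccccc2)cc(OCc2ccccc2)c1C(=O)Oc1cc(C)c(C(=O)O)c(OC)c1 | intermediate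
8 | methyl 2,4-dihydroxy-6-methylbenzoate (methyl orsellinate) | COC(=O)c1c(C)cc(O)cc1O | starting material
9 | 4-{[2,4-bis(benzyloxy)-6-methylbenzoyl]oxy}-2-methoxy-6-methylbenzoic trifluoroacetic anhydride | Cc1cc(OCc2ccccc2)cc(OCc2ccccc2)c1C(=O)Oc1cc(C)c(C(=O)OC(=O)C(F)(F)F)c(OC)c1 | intermediate
10 | methyl 4-[(4-{[2,4-bis(benzyloxy)-6-methylbenzoyl]oxy}-2-methoxy-6-methylbenzoyl)oxy]-2-hydroxy-6-methylbenzoate | COC(=O)c1c(C)cc(OC(=O)c2c(C)cc(OC(=O)c3c(C)cc(OCc4ccccc4)cc3OCc5ccccc5)cc2OC)cc1O | intermediate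
11 | methyl 4-[(4-{[2,4-dihydroxy-6-methylbenzoyl]oxy}-2-methoxy-6-methylbenzoyl)oxy]-2-hydroxy-6-methylbenzoate (methyl 2'-O-methylgyrophorate, CNP0563156.0) | COC(=O)c1c(C)cc(OC(=O)c2c(C)cc(OC(=O)c3c(C)cc(O)cc3O)cc2OC)cc1O | target

**Total step count:** 7
**Longest linear sequence:** 7 (steps 1 to 7; 1 re-enters at step 3 and 8 enters at step 6 as purchased materials)

**Three steps most likely to fail**

**Step 6.** The late-stage, doubly ortho-substituted acid 7 may couple slowly. The acidic medium could also scramble the existing depside bond or acylate O-2 of 8.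
- The fallback reverses the order of assembly: the B–C bond is made first with a simple acid and the A–B bond last. It sets out from 8 and comes back at 10.
- Compound 8 is benzylated only at its free 4-OH (BnBr 1.05 equiv, K2CO3, acetone, reflux) to give methyl 4-(benzyloxy)-2-hydroxy-6-methylbenzoate F1.
- Methylation (MeI, K2CO3, DMF) gives methyl 4-(benzyloxy)-2-methoxy-6-methylbenzoate F2, and saponification (KOH, DMSO/H2O, 100 °C) gives 4-(benzyloxy)-2-methoxy-6-methylbenzoic acid F3.
- This cheap acid can be used in excess. It is activated with TFAA in toluene as 4-(benzyloxy)-2-methoxy-6-methylbenzoic trifluoroacetic anhydride F4 and joined to a second portion of 8, giving methyl 4-{[4-(benzyloxy)-2-methoxy-6-methylbenzoyl]oxy}-2-hydroxy-6-methylbenzoate F5.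
- Hydrogenolysis (H2, Pd/C, EtOAc) gives methyl 2-hydroxy-4-[(4-hydroxy-2-methoxy-6-methylbenzoyl)oxy]-6-methylbenzoate F6.
- The only non-chelated OH of this phenol is acylated by 3 through 4 (TFAA, toluene) to give 10.

**Step 5.** HOCl may chlorinate the very electron-rich ring A (C-3 lies between two benzyloxy groups). Oxidation of the di-ortho-substituted aldehyde 6 may also be sluggish.
- The fallback brings ring B in at the carboxylic acid oxidation level as an allyl ester, so nothing has to be oxidised after the depside bond exists. It sets out from 3 and comes back at 7.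
- Commercial orsellinic acid is alkylated on the carboxylate only (allyl bromide, KHCO3, DMF, rt) to give allyl 2,4-dihydroxy-6-methylbenzoate F7.
- Acid 3, through 4 (TFAA, toluene), acylates its free 4-OH to give allyl 4-{[2,4-bis(benzyloxy)-6-methylbenzoyl]oxy}-2-hydroxy-6-methylbenzoate F8.
- MeI/K2CO3 in DMF gives allyl 4-{[2,4-bis(benzyloxy)-6-methylbenzoyl]oxy}-2-methoxy-6-methylbenzoate F9.
- Pd(PPh3)4 (cat.) and morpholine in THF at rt remove the allyl ester by π-allyl transfer. This is insensitive to hindrance at the carbonyl and spares the benzyl ethers and the depside, giving 7.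

**Step 4.** The chelated, weakly nucleophilic 2'-phenoxide of 5 may react slowly. Base-induced cleavage or transacylation of the aryl ester could then compete.
- The fallback installs the methyl ether before the depside bond is made. It sets out from 1 and comes back at 6, replacing steps 3 and 4.
- Compound 1 is allylated only at the free 4-OH (allyl bromide 1.05 equiv, K2CO3, acetone, rt) to give 4-(allyloxy)-2-hydroxy-6-methylbenzaldehyde F10.
- Methylation (MeI, K2CO3, DMF) gives 4-(allyloxy)-2-methoxy-6-methylbenzaldehyde F11.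
- Deallylation (Pd(PPh3)4 cat., morpholine, THF) gives 4-hydroxy-2-methoxy-6-methylbenzaldehyde F12.
- The single OH of this phenol is acylated by 3 through 4 (TFAA, toluene) to give 6 with no regiochemical question.

**Further compounds**
F1 | step 6 | methyl 4-(benzyloxy)-2-hydroxy-6-methylbenzoate | COC(=O)c1c(C)cc(OCc2ccccc2)cc1O
F2 | step 6 | methyl 4-(benzyloxy)-2-methoxy-6-methylbenzoate | COC(=O)c1c(C)cc(OCc2ccccc2)cc1OC
F3 | step 6 | 4-(benzyloxy)-2-methoxy-6-methylbenzoic acid | OC(=O)c1c(C)cc(OCc2ccccc2)cc1OC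
F4 | step 6 | 4-(benzyloxy)-2-methoxy-6-methylbenzoic trifluoroacetic anhydride | FC(F)(F)C(=O)OC(=O)c1c(C)cc(OCc2ccccc2)cc1OC
F5 | step 6 | methyl 4-{[4-(benzyloxy)-2-methoxy-6-methylbenzoyl]oxy}-2-hydroxy-6-methylbenzoate | COC(=O)c1c(C)cc(OC(=O)c2c(C)cc(OCc3ccccc3)cc2OC)cc1O
F6 | step 6 | methyl 2-hydroxy-4-[(4-hydroxy-2-methoxy-6-methylbenzoyl)oxy]-6-methylbenzoate | COC(=O)c1c(C)cc(OC(=O)c2c(C)cc(O)cc2OC)cc1O
F7 | step 5 | allyl 2,4-dihydroxy-6-methylbenzoate | C=CCOC(=O)c1c(C)cc(O)cc1O
F8 | step 5 | allyl 4-{[2,4-bis(benzyloxy)-6-methylbenzoyl]oxy}-2-hydroxy-6-methylbenzoate | C=CCOC(=O)c1c(C)cc(OC(=O)c2c(C)cc(OCc3ccccc3)cc2OCc4ccccc4)cc1O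
F9 | step 5 | allyl 4-{[2,4-bis(benzyloxy)-6-methylbenzoyl]oxy}-2-methoxy-6-methylbenzoate | C=CCOC(=O)c1c(C)cc(OC(=O)c2c(C)cc(OCc3ccccc3)cc2OCc4ccccc4)cc1OC
F10 | step 4 | 4-(allyloxy)-2-hydroxy-6-methylbenzaldehyde | C=CCOc1cc(C)c(C=O)c(O)c1
F11 | step 4 | 4-(allyloxy)-2-methoxy-6-methylbenzaldehyde | C=CCOc1cc(C)c(C=O)c(OC)c1
F12 | step 4 | 4-hydroxy-2-methoxy-6-methylbenzaldehyde | Oc1cc(C)c(C=O)c(OC)c1
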